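**Remark:** ring atoms are numbered N1, C2 (CH3), C3 (OH), C4, C5, C6 (chain) in every piperidine. Enone 9 is assumed not to be a catalogue item and is made from 2,3-butanedione.

## Retrosynthetic overview

1. The 2-substituted (E)-enal is the aldol-condensation seam of two identical C12 aldehydes, each carrying one (2S,3S,6R)-piperidine, so one monomer (N-Boc aldehyde 18) is made and dimerised at the end.
2. Each piperidine is cut at C4–C5 and N1–C2 ([3+3]): N1–C6–C5 with the C12 chain comes from L-serine as a β-amido alkylzinc iodide; CH3–C2–C3(O)–C4 comes from 2,3-butanedione as the captodative enone 9.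
3. Enabling feature: the vicinal N1–C2H(CH3)/C3H(OH) pair is the reduced form of an α-amino ketone, which is the Heyns isomer of the α-hydroxy imine formed when the C6 amine meets a C2 ketone beside a C3 carbinol. At that oxidation level C3 is trigonal and C2 is epimerisable, 1,3 to C6 across N1.
4. Stereochemistry: only C6 is bought. The ring closure sets C2 cis to C6 by equilibration, then hydride sets C3 cis to C2.
5. Ring order: the piperidine is the only ring made (step 6, once, on the monomer; both rings of the target stem from it). The oxazolidine of 3 is carried and opened in step 3.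

Key step: step 6

## Route

Step 1
Reactants: 1 methyl 11-bromoundecanoate
Product: 2 (11-methoxy-11-oxoundecyl)triphenylphosphonium bromide
Conditions: PPh3, MeCN, reflux
Reagents that add atoms: triphenylphosphine, c1ccc(cc1)P(c1ccccc1)c1ccccc1
Why: SN2 quaternisation of the phosphine by the primary bromide (phosphonium salt formation) should proceed cleanly and leave the methyl ester untouched.

Step 2
Reactants: 2 (11-methoxy-11-oxoundecyl)triphenylphosphonium bromide; 3 tert-butyl (4S)-4-formyl-2,2-dimethyl-1,3-oxazolidine-3-carboxylate (L-serine-derived aldehyde)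
Product: 4 tert-butyl (4R)-4-[(1Z)-12-methoxy-12-oxododec-1-en-1-yl]-2,2-dimethyl-1,3-oxazolidine-3-carboxylate
Conditions: NaN(SiMe3)2 (1 equiv), THF, −78 °C, then 3, −78 → 20 °C
Reagents that add atoms: none
Why: Wittig olefination with the non-stabilised ylide under salt-free, low-temperature conditions should give the Z-alkene without epimerising the serine-derived centre, which is carried and not created here (the descriptor changes from S to R only through the priority rules).

Step 3
Reactants: 4 tert-butyl (4R)-4-[(1Z)-12-methoxy-12-oxododec-1-en-1-yl]-2,2-dimethyl-1,3-oxazolidine-3-carboxylate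
Product: 6 methyl (13R)-13-[(tert-butoxycarbonyl)amino]-14-hydroxytetradecanoate, via saturated oxazolidine 5 (not isolated)
Conditions: H2 (1 atm), Pd/C, MeOH, 20 °C; filter; TsOH·H2O (0.1 equiv), MeOH, 20 °C
Reagents that add atoms: none
Why: Heterogeneous hydrogenation saturates the alkene, and acid-catalysed transacetalisation in methanol then opens the N,O-acetonide, while the Boc carbamate and the methyl ester should survive catalytic TsOH.

Step 4
Reactants: 6 methyl (13R)-13-[(tert-butoxycarbonyl)amino]-14-hydroxytetradecanoate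
Product: 7 methyl (13R)-13-[(tert-butoxycarbonyl)amino]-14-iodotetradecanoate
Conditions: PPh3, I2, imidazole, CH2Cl2, 0 → 20 °C; used at once
Reagents that add atoms: iodine, II
Why: Appel-type iodination converts the primary alcohol into the iodide by SN2 at CH2, so the adjacent C13 centre (the future C6) is not touched.

Step 5
Reactants: 8 2,3-butanedione
Product: 9 3-oxobut-1-en-2-yl acetate
Conditions: isopropenyl acetate, TsOH·H2O (cat.), reflux, acetone distilled off
Reagents that add atoms: isopropenyl acetate, CC(=C)OC(C)=O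
Why: Acid-catalysed enol-ester exchange on the readily enolised 1,2-diketone should give the mono enol acetate, a captodative 1-acetylvinyl ester of a known class.

Step 6
Reactants: 7 methyl (13R)-13-[(tert-butoxycarbonyl)amino]-14-iodotetradecanoate; 9 3-oxobut-1-en-2-yl acetate
Product: 14 methyl 12-[(2R,6S)-6-methyl-5-oxopiperidin-2-yl]dodecanoate hydrochloride, via alkylzinc iodide 10 (not isolated), via enol silyl ether adduct 11 (not isolated), via amino ketol hydrochloride 12 (not isolated), via cyclic hydroxy imine 13 (not isolated)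
Conditions: (a) Zn (activated), DMF, 0 → 20 °C; (b) CuBr·SMe2 (0.1 equiv), 9, Me3SiCl, −20 → 20 °C; (c) same flask, HCl in MeOH (3 M), 20 → 40 °C; (d) NaOAc/AcOH–H2O to pH 5, argon, 50 °C; basic extraction, then HCl in Et2O
Reagents that add atoms: hydrogen chloride, Cl
Why: Proposed new method: the β-amido alkylzinc iodide 10 adds 1,4 (copper-catalysed, Me3SiCl-trapped) to the captodative enone 9 and forges C4–C5; methanolic HCl then strips Boc, silyl and acetyl, and at pH 5 the C6 amine condenses with the C2 ketone of ketol 12 (6-exo-trig addition, N1–C2 bond) to give the α-hydroxy imine 13, which tautomerises through the planar enaminol N1–C2=C3–OH to the α-amino ketone (Heyns rearrangement). The closest known reaction types are the zinc/copper conjugate addition–deprotection–cyclic imine sequence used for 6-substituted pipecolates and the Heyns (Voigt) conversion of α-hydroxy ketones plus amines into α-amino ketones; the new element is their fusion into one [3+3] annulation that ends at the piperidin-3-one. The only new stereocentre, C2, is set under thermodynamic control by the purchased C6 centre: in the N–H chair only the cis isomer has the 2-methyl and 6-alkyl groups both equatorial, so both C3 epimers of 12 and both C2 epimers of the ketone should drain into (2S,6R)-14, while C6 itself is never enolisable. Regioselectivity is secured in the substrate: on hydrolysis the enol silyl ether of 11 is protonated at C3 because OSiMe3 is a far better donor than OAc, which places the ketone at C2 and the carbinol at C3, so the amine can close only the six-membered ring and not a pyrroline. Chemoselectivity rests on the mild zinc reagent, which leaves the methyl ester and the carbamate alone, and on exclusion of oxygen, which keeps the enaminol from aromatising.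

Step 7
Reactants: 14 methyl 12-[(2R,6S)-6-methyl-5-oxopiperidin-2-yl]dodecanoate hydrochloride
Product: 16 (2S,3S,6R)-6-(12-hydroxydodecyl)-2-methylpiperidin-3-ol, via hydroxy ester 15 (not isolated)
Conditions: LiBH(s-Bu)3 (3.5 equiv), THF, −78 °C; then LiBH4, MeOH (3 equiv each), −78 → 20 °C
Reagents that add atoms: none
Why: Substrate-controlled hydride reduction: the bulky borohydride should attack the C3 carbonyl of the diequatorial chair from the equatorial side (as with 2-methylcyclohexanone) and give the axial 3-OH cis to the 2-methyl (3S); LiBH4/MeOH then reduces the methyl ester to the primary alcohol.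

Step 8
Reactants: 16 (2S,3S,6R)-6-(12-hydroxydodecyl)-2-methylpiperidin-3-ol
Product: 17 tert-butyl (2S,3S,6R)-3-hydroxy-6-(12-hydroxydodecyl)-2-methylpiperidine-1-carboxylate
Conditions: Boc2O (2.5 equiv), NaHCO3, THF–H2O, 50 °C
Reagents that add atoms: di-tert-butyl dicarbonate, CC(C)(C)OC(=O)OC(=O)OC(C)(C)C
Why: Carbamate formation with Boc2O without an acyl-transfer catalyst is selective for the secondary amine over both hydroxyl groups; warming compensates for the hindered 2,6-disubstituted nitrogen.

Step 9
Reactants: 17 tert-butyl (2S,3S,6R)-3-hydroxy-6-(12-hydroxydodecyl)-2-methylpiperidine-1-carboxylate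
Product: 18 tert-butyl (2S,3S,6R)-3-hydroxy-2-methyl-6-(12-oxododecyl)piperidine-1-carboxylate
Conditions: TEMPO (0.1 equiv), PhI(OAc)2 (1.1 equiv), CH2Cl2, 20 °C
Reagents that add atoms: none
Why: Oxoammonium-mediated oxidation is selective for the primary alcohol, and the hindered axial secondary alcohol next to C2 should remain.

Step 10
Reactants: 18 tert-butyl (2S,3S,6R)-3-hydroxy-2-methyl-6-(12-oxododecyl)piperidine-1-carboxylate (two molecules)
Product: 19 tert-butyl (2S,3S,6R)-6-[(12E)-13-formyl-23-{(2R,5S,6S)-1-(tert-butoxycarbonyl)-5-hydroxy-6-methylpiperidin-2-yl}tricos-12-en-1-yl]-3-hydroxy-2-methylpiperidine-1-carboxylate (the N,N'-di-Boc target)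
Conditions: pyrrolidine (0.2 equiv), PhCO2H (0.2 equiv), toluene, 40 °C
Reagents that add atoms: none
Why: Amine-catalysed (enamine/iminium) self-aldol condensation of the linear aldehyde followed by dehydration should give the thermodynamically preferred (E)-2-alkyl-2-enal with CHO trans to the β-alkyl group, and the α-branched enal formed no longer forms an enamine, so the reaction should stop at the dimer.

Step 11
Reactants: 19 the N,N'-di-Boc enal
Product: 20 (2E)-14-[(2R,5S,6S)-5-hydroxy-6-methylpiperidin-2-yl]-2-{10-[(2R,5S,6S)-5-hydroxy-6-methylpiperidin-2-yl]decyl}tetradec-2-enal (target)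
Conditions: CF3CO2H–CH2Cl2 (1:4), 0 → 20 °C; cold aqueous NaHCO3
Reagents that add atoms: none
Why: Acidolysis of both tert-butyl carbamates leaves the enal, the alkene geometry and the alcohols intact, and the hindered secondary amines are released only in the cold bicarbonate work-up.

## Compound list

1 | methyl 11-bromoundecanoate | COC(=O)CCCCCCCCCCBr | starting material
2 | (11-methoxy-11-oxoundecyl)triphenylphosphonium bromide | COC(=O)CCCCCCCCCC[P+](c1ccccc1)(c1ccccc1)c1ccccc1.[Br-] | intermediate
3 | tert-butyl (4S)-4-formyl-2,2-dimethyl-1,3-oxazolidine-3-carboxylate | CC1(C)OC[C@@H](C=O)N1C(=O)OC(C)(C)C | starting material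
4 | tert-butyl (4R)-4-[(1Z)-12-methoxy-12-oxododec-1-en-1-yl]-2,2-dimethyl-1,3-oxazolidine-3-carboxylate | CC1(C)OC[C@@H](/C=C\CCCCCCCCCC(=O)OC)N1C(=O)OC(C)(C)C | intermediate
5 | tert-butyl (4R)-4-(12-methoxy-12-oxododecyl)-2,2-dimethyl-1,3-oxazolidine-3-carboxylate | CC1(C)OC[C@@H](CCCCCCCCCCCC(=O)OC)N1C(=O)OC(C)(C)C | intermediate (not isolated)
6 | methyl (13R)-13-[(tert-butoxycarbonyl)amino]-14-hydroxytetradecanoate | OC[C@@H](CCCCCCCCCCCC(=O)OC)NC(=O)OC(C)(C)C | intermediate
7 | methyl (13R)-13-[(tert-butoxycarbonyl)amino]-14-iodotetradecanoate | IC[C@@H](CCCCCCCCCCCC(=O)OC)NC(=O)OC(C)(C)C | intermediate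
8 | 2,3-butanedione | CC(=O)C(C)=O | starting material
9 | 3-oxobut-1-en-2-yl acetate | CC(=O)OC(=C)C(C)=O | intermediate
10 | methyl (13R)-13-[(tert-butoxycarbonyl)amino]-14-(iodozincio)tetradecanoate | I[Zn]C[C@@H](CCCCCCCCCCCC(=O)OC)NC(=O)OC(C)(C)C | intermediate (not isolated)
11 | methyl (13R)-16-acetoxy-13-[(tert-butoxycarbonyl)amino]-17-[(trimethylsilyl)oxy]octadec-16-enoate (E/Z mixture) | CC(O[Si](C)(C)C)=C(OC(C)=O)CC[C@@H](CCCCCCCCCCCC(=O)OC)NC(=O)OC(C)(C)C | intermediate (not isolated)
12 | methyl (13R)-13-amino-16-hydroxy-17-oxooctadecanoate hydrochloride (C16 epimers) | CC(=O)C(O)CC[C@@H](CCCCCCCCCCCC(=O)OC)N.Cl | intermediate (not isolated)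
13 | methyl 12-[(2R)-5-hydroxy-6-methyl-2,3,4,5-tetrahydropyridin-2-yl]dodecanoate (C5 epimers) | CC1=N[C@H](CCCCCCCCCCCC(=O)OC)CCC1O | intermediate (not isolated)
14 | methyl 12-[(2R,6S)-6-methyl-5-oxopiperidin-2-yl]dodecanoate hydrochloride | C[C@@H]1N[C@H](CCCCCCCCCCCC(=O)OC)CCC1=O.Cl | intermediate
15 | methyl 12-[(2R,5S,6S)-5-hydroxy-6-methylpiperidin-2-yl]dodecanoate | C[C@@H]1N[C@H](CCCCCCCCCCCC(=O)OC)CC[C@@H]1O | intermediate (not isolated)
16 | (2S,3S,6R)-6-(12-hydroxydodecyl)-2-methylpiperidin-3-ol | C[C@@H]1N[C@H](CCCCCCCCCCCCO)CC[C@@H]1O | intermediate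
17 | tert-butyl (2S,3S,6R)-3-hydroxy-6-(12-hydroxydodecyl)-2-methylpiperidine-1-carboxylate | C[C@@H]1N(C(=O)OC(C)(C)C)[C@H](CCCCCCCCCCCCO)CC[C@@H]1O | intermediate
18 | tert-butyl (2S,3S,6R)-3-hydroxy-2-methyl-6-(12-oxododecyl)piperidine-1-carboxylate | C[C@@H]1N(C(=O)OC(C)(C)C)[C@H](CCCCCCCCCCCC=O)CC[C@@H]1O | intermediate
19 | N,N'-di-Boc target (name as in step 10) | C[C@@H]1N(C(=O)OC(C)(C)C)[C@H](CCCCCCCCCCC/C=C(/C=O)CCCCCCCCCC[C@@H]2CC[C@H](O)[C@H](C)N2C(=O)OC(C)(C)C)CC[C@@H]1O | intermediate
20 | (2E)-14-[(2R,5S,6S)-5-hydroxy-6-methylpiperidin-2-yl]-2-{10-[(2R,5S,6S)-5-hydroxy-6-methylpiperidin-2-yl]decyl}tetradec-2-enal | C[C@@H]1N[C@H](CCCCCCCCCCC/C=C(/C=O)CCCCCCCCCC[C@@H]2CC[C@H](O)[C@H](C)N2)CC[C@@H]1O | target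

## Step count and risks

Total step count: 11. Longest linear sequence: 10 steps (steps 1–4 and 6–11; step 5 is a one-step side branch).

**Step 6 (proposed new method).** What may go wrong:
- the zinc reagent may lose the carbamate by β-elimination before it adds;
- the ketol may isomerise (acyloin shift) and close a five-membered imine;
- the Heyns transposition may stay incomplete, or the enaminol may be oxidised to a pyridinol.

The fallback uses known chemistry, keeps the oxygen at C3 protected and corrects C3 afterwards. It sets out from 7 and 8 and comes back to the route at 17. Silylation of 8 (t-BuMe2SiOSO2CF3, Et3N) gives 3-[(tert-butyldimethylsilyl)oxy]but-3-en-2-one F1. The zinc reagent 10 made from 7 adds to F1 under the same CuBr·SMe2/Me3SiCl conditions to give the bis-silyl enol ether adduct F2, whose trimethylsilyl enol ether alone is cleaved with acetic-acid-buffered Bu4NF to the isolated acyclic N-Boc α-silyloxy ketone F3 (C16 epimers). CF3CO2H removes Boc and closes the cyclic imine F4, and hydrogenation over Pd/C from the face opposite the C6 chain should give the cis-2,6-piperidine silyl ether F5 (C3 epimers). Boc2O gives the carbamate F6, Bu4NF the N-Boc piperidin-3-ol epimers F7, and Dess–Martin periodinane converges both epimers on the single N-Boc piperidin-3-one F8. LiBH(s-Bu)3 (hydride anti to the 2-methyl group, which is axial under the carbamate) followed by LiBH4 then gives 17.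

**Step 10.** What may go wrong: the self-condensation may run on to trimers by Michael addition of further aldehyde to the enal, or stall at the aldol stage.

The fallback replaces the catalytic self-condensation by a directed aldol condensation through a metallated imine. It sets out from 18 and comes back at 19. Me3SiCl/imidazole gives the O-trimethylsilyl aldehyde F9. One half is condensed with cyclohexylamine to the N-cyclohexyl imine F10, which is deprotonated with LiN(i-Pr)2 at −78 °C and treated with the other half of F9 to give the β-hydroxy imine F11. Aqueous oxalic acid hydrolyses the imine, dehydrates to the (E)-enal and removes both silyl ethers to give 19.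

**Step 7.** What may go wrong: poor facial selectivity of hydride delivery to the N–H piperidinone (axial attack competing), which would give the 3-epimer.

The fallback changes from substrate control to catalyst control. It sets out from 14 and comes back at 16: an NADPH-dependent ketoreductase (alcohol dehydrogenase class, glucose/glucose dehydrogenase recycling, pH 7 buffer) selected for (S)-delivery at C3 should reduce 14 to 15, and LiBH4/MeOH then gives 16. No new compound is made.

## Further compounds

F1 | step 6 | 3-[(tert-butyldimethylsilyl)oxy]but-3-en-2-one | CC(=O)C(=C)O[Si](C)(C)C(C)(C)C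
F2 | step 6 | methyl (13R)-13-[(tert-butoxycarbonyl)amino]-16-[(tert-butyldimethylsilyl)oxy]-17-[(trimethylsilyl)oxy]octadec-16-enoate | CC(O[Si](C)(C)C)=C(O[Si](C)(C)C(C)(C)C)CC[C@@H](CCCCCCCCCCCC(=O)OC)NC(=O)OC(C)(C)C
F3 | step 6 | methyl (13R)-13-[(tert-butoxycarbonyl)amino]-16-[(tert-butyldimethylsilyl)oxy]-17-oxooctadecanoate (C16 epimers) | CC(=O)C(O[Si](C)(C)C(C)(C)C)CC[C@@H](CCCCCCCCCCCC(=O)OC)NC(=O)OC(C)(C)C
F4 | step 6 | methyl 12-[(2R)-5-[(tert-butyldimethylsilyl)oxy]-6-methyl-2,3,4,5-tetrahydropyridin-2-yl]dodecanoate (C5 epimers) | CC1=N[C@H](CCCCCCCCCCCC(=O)OC)CCC1O[Si](C)(C)C(C)(C)C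
F5 | step 6 | methyl 12-[(2R,6S)-5-[(tert-butyldimethylsilyl)oxy]-6-methylpiperidin-2-yl]dodecanoate (C5 epimers) | C[C@@H]1N[C@H](CCCCCCCCCCCC(=O)OC)CCC1O[Si](C)(C)C(C)(C)C
F6 | step 6 | tert-butyl (2S,6R)-3-[(tert-butyldimethylsilyl)oxy]-6-(12-methoxy-12-oxododecyl)-2-methylpiperidine-1-carboxylate (C3 epimers) | C[C@@H]1N(C(=O)OC(C)(C)C)[C@H](CCCCCCCCCCCC(=O)OC)CCC1O[Si](C)(C)C(C)(C)C
F7 | step 6 | tert-butyl (2S,6R)-3-hydroxy-6-(12-methoxy-12-oxododecyl)-2-methylpiperidine-1-carboxylate (C3 epimers) | C[C@@H]1N(C(=O)OC(C)(C)C)[C@H](CCCCCCCCCCCC(=O)OC)CCC1O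
F8 | step 6 | tert-butyl (2S,6R)-6-(12-methoxy-12-oxododecyl)-2-methyl-3-oxopiperidine-1-carboxylate | C[C@@H]1N(C(=O)OC(C)(C)C)[C@H](CCCCCCCCCCCC(=O)OC)CCC1=O
F9 | step 10 | tert-butyl (2S,3S,6R)-2-methyl-6-(12-oxododecyl)-3-[(trimethylsilyl)oxy]piperidine-1-carboxylate | C[C@@H]1N(C(=O)OC(C)(C)C)[C@H](CCCCCCCCCCCC=O)CC[C@@H]1O[Si](C)(C)C
F10 | step 10 | tert-butyl (2S,3S,6R)-6-[(12E)-12-(cyclohexylimino)dodecyl]-2-methyl-3-[(trimethylsilyl)oxy]piperidine-1-carboxylate | C[C@@H]1N(C(=O)OC(C)(C)C)[C@H](CCCCCCCCCCC/C=N/C2CCCCC2)CC[C@@H]1O[Si](C)(C)C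
F11 | step 10 | β-hydroxy N-cyclohexyl imine from F10 and F9 (aldol adduct, carbinol and α-carbon epimers, both rings N-Boc and O-trimethylsilyl) | C[C@@H]1N(C(=O)OC(C)(C)C)[C@H](CCCCCCCCCCCC(O)C(/C=N/C3CCCCC3)CCCCCCCCCC[C@@H]2CC[C@H](O[Si](C)(C)C)[C@H](C)N2C(=O)OC(C)(C)C)CC[C@@H]1O[Si](C)(C)C
F0 | step 7 | none | none
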